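**Retrosynthetic overview**

1. Target ⇐ global desilylation of its 3,10-bis-TES ether.
2. Bis-TES ether ⇐ one-flask Nozaki–Hiyama–Kishi closure of the C5–C6 bond (ten-membered carbocycle), after which the C6 chromium alkoxide lactonises onto the C12 acrylate ester (γ-lactone); the precursor is fully acyclic.
3. Acyclic iodo-aldehyde ⇐ acetal unveiling ⇐ boron aldol (C2–C3) of a methyl ketone with (Z)-3-iodo-2-methylacrolein (sets C3, carries the 4Z alkene).
4. Methyl ketone ⇐ acylation/silylation ⇐ indium Barbier coupling (C7–C8) of a (Z)-2-(bromomethyl)enoate carrying C6 as a dimethyl acetal with a β-hydroxy aldehyde ⇐ Cu–box Mukaiyama aldol on butane-2,3-dione (sets C10).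
5. Ring order: no ring until step 13; there the carbocycle forms first (C–C), then the lactone (C–O) in the same operation.

Convention/assumption: germacrane numbering is used for positions (C1 ketone, C3 carbinol, C4=C5, C6 lactone carbinol, C7, C8 ester carbinol, C10 tertiary carbinol, C11=C13, C12 lactone C=O), the target being (3R,4Z,6R,7R,8R,10R); the facial sense of the Cu–box aldol on butane-2,3-dione is assumed to follow the pyruvate series.

**Route**

Step 1
Reactants: 1 S-ethyl ethanethioate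
Product: 3 [1-(ethylsulfanyl)ethenyl]oxy(trimethyl)silane, via lithium thioester enolate 2 (not isolated)
Conditions: LDA, THF, −78 °C; then TMSCl, −78 °C → rt; distil
Reagents that add atoms: chlorotrimethylsilane, C[Si](C)(C)Cl
Why: Kinetic deprotonation of the thioester and O-silylation of the lithium enolate (silyl ketene thioacetal formation); no stereocentre is formed.

Step 2
Reactants: 3 [1-(ethylsulfanyl)ethenyl]oxy(trimethyl)silane; 4 butane-2,3-dione
Product: 6 S-ethyl (3R)-3-hydroxy-3-methyl-4-oxopentanethioate, via silyl ether 5 (not isolated)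
Conditions: [Cu((R,R)-t-Bu-box)](OTf)2 (10 mol%), THF, −78 °C; then 1 M HCl
Reagents that add atoms: none
Why: Evans Cu(II)–bis(oxazoline) Mukaiyama aldol in which the 1,2-diketone chelates the square-planar copper and the ketene acetal adds to the unshielded carbonyl face, setting C10 (R); silyl transfer gives the TMS ether, which aqueous HCl cleaves.

Step 3
Reactants: 6 S-ethyl (3R)-3-hydroxy-3-methyl-4-oxopentanethioate
Product: 7 (3R)-3-hydroxy-3-methyl-4-oxopentanal
Conditions: Et3SiH, 10% Pd/C, acetone, rt; used crude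
Reagents that add atoms: none
Why: Fukuyama reduction (Pd insertion into the C–S bond, hydride from the silane) converts only the thioester into the aldehyde and leaves the ketone, the tertiary alcohol and C10 untouched.

Step 4
Reactants: 8 methyl prop-2-enoate; 9 2,2-dimethoxyacetaldehyde
Product: 10 methyl 3-hydroxy-4,4-dimethoxy-2-methylidenebutanoate (racemic)
Conditions: DABCO (30 mol%), dioxane–H2O, rt
Reagents that add atoms: none
Why: Morita–Baylis–Hillman reaction of the acrylate with an activated α-alkoxy aldehyde; the carbinol centre is destroyed in step 5, so no stereocontrol is needed.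

Step 5
Reactants: 10 methyl 3-hydroxy-4,4-dimethoxy-2-methylidenebutanoate
Product: 11 methyl (2Z)-2-(bromomethyl)-4,4-dimethoxybut-2-enoate
Conditions: NBS, Me2S, CH2Cl2, 0 °C → rt
Reagents that add atoms: N-bromosuccinimide, O=C1CCC(=O)N1Br
Why: Corey–Kim-type activation of the Baylis–Hillman alcohol and SN2′ return of bromide give the rearranged primary allylic bromide, preferentially as the (Z)-isomer (ester trans to the acetal carbon), under neutral conditions that spare the acetal.

Step 6
Reactants: 7 (3R)-3-hydroxy-3-methyl-4-oxopentanal; 11 methyl (2Z)-2-(bromomethyl)-4,4-dimethoxybut-2-enoate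
Product: 12 methyl (3R,4R,6R)-3-(dimethoxymethyl)-4,6-dihydroxy-6-methyl-2-methylidene-7-oxooctanoate
Conditions: In powder, THF–H2O (1:1), rt; no acid in work-up
Reagents that add atoms: none
Why: Indium Barbier 2-(alkoxycarbonyl)allylation in which the (Z)-allylindium adds at its γ-carbon through a chair transition state to give the syn C7/C8 pair, while In(III) chelation by the aldehyde oxygen and the free α-ketol hydroxyl directs attack so that C8–O is 1,3-anti to C10–O (7R,8R).

Step 7
Reactants: 12 methyl (3R,4R,6R)-3-(dimethoxymethyl)-4,6-dihydroxy-6-methyl-2-methylidene-7-oxooctanoate; 13 3-methylbutanoic anhydride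
Product: 14 methyl (3R,4R,6R)-3-(dimethoxymethyl)-6-hydroxy-6-methyl-4-(3-methylbutanoyloxy)-2-methylidene-7-oxooctanoate
Conditions: DMAP (cat.), pyridine, CH2Cl2, 0 °C
Reagents that add atoms: none
Why: DMAP-catalysed acylation is selective for the secondary C8 hydroxyl over the tertiary C10 hydroxyl and outruns lactonisation onto the conjugated methyl ester; no stereocentre is touched.

Step 8
Reactants: 14 methyl (3R,4R,6R)-3-(dimethoxymethyl)-6-hydroxy-6-methyl-4-(3-methylbutanoyloxy)-2-methylidene-7-oxooctanoate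
Product: 15 methyl (3R,4R,6R)-3-(dimethoxymethyl)-6-methyl-4-(3-methylbutanoyloxy)-2-methylidene-7-oxo-6-(triethylsilyloxy)octanoate
Conditions: TESCl, imidazole, DMAP (cat.), DMF, 40 °C
Reagents that add atoms: chlorotriethylsilane, CC[Si](Cl)(CC)CC
Why: Silylation of the tertiary alcohol with the chloride/imidazole couple (the triflate would ionise the acetal) stops C10–OH from later forming a six-membered lactol with the C6 aldehyde.

Step 9
Reactants: 16 prop-2-yn-1-ol
Product: 18 (2Z)-3-iodo-2-methylprop-2-en-1-ol, via alkenylmagnesium chelate 17 (not isolated)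
Conditions: MeMgBr, CuI (10 mol%), THF, −10 °C → rt; then I2, −78 → 0 °C
Reagents that add atoms: methylmagnesium bromide, C[Mg]Br; iodine, II
Why: Duboudin copper-catalysed anti-carbomagnesiation of the propargyl alkoxide puts methyl on C4 and magnesium on C5 cis to the CH2O arm, and iodinolysis with retention gives the (Z)-iodide that becomes the 4Z ring alkene.

Step 10
Reactants: 18 (2Z)-3-iodo-2-methylprop-2-en-1-ol
Product: 19 (2Z)-3-iodo-2-methylprop-2-enal
Conditions: MnO2, CH2Cl2, rt, dark; used at once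
Reagents that add atoms: none
Why: Activated MnO2 oxidises only the allylic alcohol and, kept neutral and dark, does not isomerise the (Z)-iodoenal.

Step 11
Reactants: 15 methyl (3R,4R,6R)-3-(dimethoxymethyl)-6-methyl-4-(3-methylbutanoyloxy)-2-methylidene-7-oxo-6-(triethylsilyloxy)octanoate; 19 (2Z)-3-iodo-2-methylprop-2-enal
Product: 21 methyl (3R,4R,6R,9R,10Z)-3-(dimethoxymethyl)-9-hydroxy-11-iodo-6,10-dimethyl-4-(3-methylbutanoyloxy)-2-methylidene-7-oxo-6-(triethylsilyloxy)undec-10-enoate, via enol borinate 20 (not isolated)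
Conditions: (−)-Ipc2BCl, Et3N, Et2O, −78 → 0 °C; then 19, −78 → −20 °C; H2O2, pH 7 buffer, MeOH
Reagents that add atoms: none
Why: Paterson boron aldol in which the ketone enolises on its only enolisable side (C2) and the (−)-Ipc2B enolate adds to the re face of the (Z)-enal under reagent control (the (+)-reagent gives the S carbinol in analogous methyl ketone/(Z)-enal couplings), setting C3 (R).

Step 12
Reactants: 21 methyl (3R,4R,6R,9R,10Z)-3-(dimethoxymethyl)-9-hydroxy-11-iodo-6,10-dimethyl-4-(3-methylbutanoyloxy)-2-methylidene-7-oxo-6-(triethylsilyloxy)undec-10-enoate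
Product: 23 methyl (3R,4R,6R,9R,10Z)-3-formyl-11-iodo-6,10-dimethyl-4-(3-methylbutanoyloxy)-2-methylidene-7-oxo-6,9-bis(triethylsilyloxy)undec-10-enoate, via collidinium salt 22 (not isolated)
Conditions: TESOTf, 2,4,6-collidine, CH2Cl2, 0 °C; then H2O
Reagents that add atoms: triethylsilyl trifluoromethanesulfonate, CC[Si](CC)(CC)OS(=O)(=O)C(F)(F)F; water, O
Why: Fujioka–Kita acetal cleavage converts the dimethyl acetal into a collidinium salt that water hydrolyses to the aldehyde without acid (so the tertiary TES ether, the β-acyloxy aldehyde and C7 survive), and the same reagent silylates the C3 hydroxyl.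

Step 13
Reactants: 23 methyl (3R,4R,6R,9R,10Z)-3-formyl-11-iodo-6,10-dimethyl-4-(3-methylbutanoyloxy)-2-methylidene-7-oxo-6,9-bis(triethylsilyloxy)undec-10-enoate
Product: 25 3,10-bis-O-triethylsilyl ether of the target (3R,4Z,6R,7R,8R,10R), via macrocyclic hydroxy ester 24 (not isolated)
Conditions: CrCl2 (8 equiv), NiCl2 (1 mol%), DMSO–THF, rt, 2 mM, slow addition
Reagents that add atoms: none
Why: Nozaki–Hiyama–Kishi alkenylation in which Ni/Cr exchange of the C5–I bond occurs with retention (4Z fixed) and the alkenylchromium adds to the aldehyde to close the ten-membered ring, after which the Cr(III) C6 alkoxide attacks the adjacent acrylate ester (the same array as in chromium 2-(alkoxycarbonyl)allylations) to close the γ-lactone; C6 (R, trans-lactone) is expected from Felkin–Anh attack anti to the C8 branch held back in the cyclic transition state.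

Step 14
Reactants: 25 3,10-bis-O-triethylsilyl ether of the target
Product: 26 (3R,4Z,6R,7R,8R,10R)-3,10-dihydroxy-1-oxogermacra-4,11(13)-dien-6,12-olid-8-yl 3-methylbutanoate (target)
Conditions: HF·pyridine, pyridine, THF, 0 °C → rt
Reagents that add atoms: none
Why: Fluoride cleaves the secondary allylic and the tertiary triethylsilyl ether without touching the α-methylene lactone, the isovalerate or the β-hydroxy ketone; no stereocentre changes.

**Compound list**

1 | S-ethyl ethanethioate | CC(=O)SCC | starting material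
2 | lithium 1-(ethylsulfanyl)ethen-1-olate (not isolated) | [Li+].[O-]C(=C)SCC | intermediate
3 | [1-(ethylsulfanyl)ethenyl]oxy(trimethyl)silane | C=C(SCC)O[Si](C)(C)C | intermediate
4 | butane-2,3-dione | CC(=O)C(C)=O | starting material
5 | S-ethyl (3R)-3-methyl-4-oxo-3-(trimethylsilyloxy)pentanethioate (not isolated) | CCSC(=O)C[C@@](C)(O[Si](C)(C)C)C(C)=O | intermediate
6 | S-ethyl (3R)-3-hydroxy-3-methyl-4-oxopentanethioate | CCSC(=O)C[C@@](C)(O)C(C)=O | intermediate
7 | (3R)-3-hydroxy-3-methyl-4-oxopentanal | O=CC[C@@](C)(O)C(C)=O | intermediate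
8 | methyl prop-2-enoate | C=CC(=O)OC | starting material
9 | 2,2-dimethoxyacetaldehyde | COC(OC)C=O | starting material
10 | methyl 3-hydroxy-4,4-dimethoxy-2-methylidenebutanoate (racemic) | C=C(C(=O)OC)C(O)C(OC)OC | intermediate
11 | methyl (2Z)-2-(bromomethyl)-4,4-dimethoxybut-2-enoate | BrC/C(C(=O)OC)=C\C(OC)OC | intermediate
12 | methyl (3R,4R,6R)-3-(dimethoxymethyl)-4,6-dihydroxy-6-methyl-2-methylidene-7-oxooctanoate | COC(=O)C(=C)[C@@H](C(OC)OC)[C@H](O)C[C@@](C)(O)C(C)=O | intermediate
13 | 3-methylbutanoic anhydride | CC(C)CC(=O)OC(=O)CC(C)C | starting material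
14 | methyl (3R,4R,6R)-3-(dimethoxymethyl)-6-hydroxy-6-methyl-4-(3-methylbutanoyloxy)-2-methylidene-7-oxooctanoate | COC(=O)C(=C)[C@@H](C(OC)OC)[C@H](OC(=O)CC(C)C)C[C@@](C)(O)C(C)=O | intermediate
15 | methyl (3R,4R,6R)-3-(dimethoxymethyl)-6-methyl-4-(3-methylbutanoyloxy)-2-methylidene-7-oxo-6-(triethylsilyloxy)octanoate | COC(=O)C(=C)[C@@H](C(OC)OC)[C@H](OC(=O)CC(C)C)C[C@@](C)(O[Si](CC)(CC)CC)C(C)=O | intermediate
16 | prop-2-yn-1-ol | C#CCO | starting material
17 | 4-methyl-2,5-dihydro-1,2-oxamagnesole, the chelated (Z)-alkenylmagnesium alkoxide (not isolated) | CC1=C[Mg]OC1 | intermediate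
18 | (2Z)-3-iodo-2-methylprop-2-en-1-ol | I/C=C(/C)CO | intermediate
19 | (2Z)-3-iodo-2-methylprop-2-enal | I/C=C(/C)C=O | intermediate
20 | enol diisopinocampheylborinate of 15 (boron on the C7 enol oxygen of the octanoate; not isolated) | COC(=O)C(=C)[C@@H](C(OC)OC)[C@H](OC(=O)CC(C)C)C[C@@](C)(O[Si](CC)(CC)CC)C(=C)OB([C@@H]1C[C@@H]2C[C@H]([C@H]1C)C2(C)C)[C@@H]1C[C@@H]2C[C@H]([C@H]1C)C2(C)C | intermediate
21 | methyl (3R,4R,6R,9R,10Z)-3-(dimethoxymethyl)-9-hydroxy-11-iodo-6,10-dimethyl-4-(3-methylbutanoyloxy)-2-methylidene-7-oxo-6-(triethylsilyloxy)undec-10-enoate | COC(=O)C(=C)[C@@H](C(OC)OC)[C@H](OC(=O)CC(C)C)C[C@@](C)(O[Si](CC)(CC)CC)C(=O)C[C@@H](O)/C(C)=C\I | intermediate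
22 | 1-(α-methoxyalkyl)-2,4,6-trimethylpyridinium triflate derived from the acetal carbon of 21, C9 hydroxyl silylated (epimers at the new centre; not isolated) | COC(=O)C(=C)[C@@H](C(OC)[n+]1c(C)cc(C)cc1C)[C@H](OC(=O)CC(C)C)C[C@@](C)(O[Si](CC)(CC)CC)C(=O)C[C@@H](O[Si](CC)(CC)CC)/C(C)=C\I.[O-]S(=O)(=O)C(F)(F)F | intermediate
23 | methyl (3R,4R,6R,9R,10Z)-3-formyl-11-iodo-6,10-dimethyl-4-(3-methylbutanoyloxy)-2-methylidene-7-oxo-6,9-bis(triethylsilyloxy)undec-10-enoate | COC(=O)C(=C)[C@@H](C=O)[C@H](OC(=O)CC(C)C)C[C@@](C)(O[Si](CC)(CC)CC)C(=O)C[C@@H](O[Si](CC)(CC)CC)/C(C)=C\I | intermediate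
24 | macrocyclic hydroxy ester: methyl 2-(cyclodec-3-en-1-yl)prop-2-enoate with free C6 hydroxyl, 3,10-bis-TES, 8-isovalerate, 1-oxo (germacrane positions; 3R,4Z,6R,8R,10R, C7 geometry as in 25; not isolated) | COC(=O)C(=C)[C@@H]1[C@H](OC(=O)CC(C)C)C[C@@](C)(O[Si](CC)(CC)CC)C(=O)C[C@@H](O[Si](CC)(CC)CC)/C(C)=C\[C@H]1O | intermediate
25 | (3R,4Z,6R,7R,8R,10R)-1-oxo-3,10-bis(triethylsilyloxy)germacra-4,11(13)-dien-6,12-olid-8-yl 3-methylbutanoate | C=C1C(=O)O[C@@H]2/C=C(/C)[C@H](O[Si](CC)(CC)CC)CC(=O)[C@](C)(O[Si](CC)(CC)CC)C[C@@H](OC(=O)CC(C)C)[C@@H]12 | intermediate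
26 | (3R,4Z,6R,7R,8R,10R)-3,10-dihydroxy-1-oxogermacra-4,11(13)-dien-6,12-olid-8-yl 3-methylbutanoate (CNP0406522.1) | C=C1C(=O)O[C@@H]2/C=C(/C)[C@H](O)CC(=O)[C@](C)(O)C[C@@H](OC(=O)CC(C)C)[C@@H]12 | target

**Totals**

Total step count: 14.
Longest linear sequence: 10 steps (1 → 2 → 3 → 6 → 7 → 8 → 11 → 12 → 13 → 14).

**Steps most likely to fail, each with one fallback**

Step 13. The C6 configuration rests on the conformation of the ring-forming transition state. The alkenylchromium could also close a five-membered ring on the hindered C1 ketone, and aldehyde 23 can enolise or lose the C8 acyloxy group. Fallback, setting out from 15 and coming back at 26: form the lactone first and close the carbocycle through a different bond. TESOTf/2,4,6-collidine then water converts 15 into the keto aldehyde F1. Intermolecular NHK coupling of F1 with iodo alcohol 18 (CrCl2, cat. NiCl2, a Kishi sulfonamide ligand for reagent control at C6), with lactonisation in the flask, gives the lactone alcohol F2. MnO2 gives the lactone enal F3. A Danishefsky-type macroaldolisation (KHMDS, THF, −78 °C, high dilution) closes C2–C3 to the C10 silyl ether F4, and HF·pyridine then gives 26.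

Step 6. Aldehyde 7 is a sensitive β-hydroxy 1,4-keto aldehyde, and the 1,3-anti induction depends on the tridentate indium chelate at a quaternary centre. Fallback, setting out from 6 (with 10) and coming back at 15: replace the chelated metal Barbier by a non-chelated allylboration. TESOTf/2,6-lutidine converts 6 into the silyl thioester F5, and Fukuyama reduction gives the silyloxy aldehyde F6. In parallel 10 is acetylated to the acetate F7 and borylated (B2pin2, Pd2(dba)3) to the allylboronate F8. Thermal allylboration of F6 with F8 (closed chair, syn; 1,3-anti by the non-chelated polar model) gives the hydroxy ester F9, and acylation of F9 with 13 gives 15.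

Step 11. Reagent control over a quaternary α-silyloxy ketone may be mismatched, and iodoenal 19 isomerises easily. Fallback, setting out from 15 and coming back at 21: switch from the closed boron transition state to an open, catalyst-controlled Mukaiyama aldol. LiHMDS/TMSCl at −78 °C converts 15 into the silyl enol ether F10, and SiCl4 with a chiral bisphosphoramide (Denmark conditions, −78 °C) adds F10 to 19; aqueous work-up returns 21.

**Further compounds**

F1 | step 13 | methyl (3R,4R,6R)-3-formyl-6-methyl-4-(3-methylbutanoyloxy)-2-methylidene-7-oxo-6-(triethylsilyloxy)octanoate | COC(=O)C(=C)[C@@H](C=O)[C@H](OC(=O)CC(C)C)C[C@@](C)(O[Si](CC)(CC)CC)C(C)=O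
F2 | step 13 | (1R,3R)-1-[(2R,3R)-2-[(1Z)-3-hydroxy-2-methylprop-1-en-1-yl]-4-methylidene-5-oxooxolan-3-yl]-3-methyl-4-oxo-3-(triethylsilyloxy)pentyl 3-methylbutanoate | C=C1C(=O)O[C@H](/C=C(/C)CO)[C@H]1[C@H](OC(=O)CC(C)C)C[C@@](C)(O[Si](CC)(CC)CC)C(C)=O
F3 | step 13 | (1R,3R)-3-methyl-1-[(2R,3R)-4-methylidene-2-[(1Z)-2-methyl-3-oxoprop-1-en-1-yl]-5-oxooxolan-3-yl]-4-oxo-3-(triethylsilyloxy)pentyl 3-methylbutanoate | C=C1C(=O)O[C@H](/C=C(/C)C=O)[C@H]1[C@H](OC(=O)CC(C)C)C[C@@](C)(O[Si](CC)(CC)CC)C(C)=O
F4 | step 13 | (3R,4Z,6R,7R,8R,10R)-3-hydroxy-1-oxo-10-(triethylsilyloxy)germacra-4,11(13)-dien-6,12-olid-8-yl 3-methylbutanoate | C=C1C(=O)O[C@@H]2/C=C(/C)[C@H](O)CC(=O)[C@](C)(O[Si](CC)(CC)CC)C[C@@H](OC(=O)CC(C)C)[C@@H]12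
F5 | step 6 | S-ethyl (3R)-3-methyl-4-oxo-3-(triethylsilyloxy)pentanethioate | CCSC(=O)C[C@@](C)(O[Si](CC)(CC)CC)C(C)=O
F6 | step 6 | (3R)-3-methyl-4-oxo-3-(triethylsilyloxy)pentanal | O=CC[C@@](C)(O[Si](CC)(CC)CC)C(C)=O
F7 | step 6 | methyl 3-acetoxy-4,4-dimethoxy-2-methylidenebutanoate (racemic) | C=C(C(=O)OC)C(OC(C)=O)C(OC)OC
F8 | step 6 | methyl (2E)-4,4-dimethoxy-2-[(4,4,5,5-tetramethyl-1,3,2-dioxaborolan-2-yl)methyl]but-2-enoate | COC(=O)/C(CB1OC(C)(C)C(C)(C)O1)=C/C(OC)OC
F9 | step 6 | methyl (3R,4R,6R)-3-(dimethoxymethyl)-4-hydroxy-6-methyl-2-methylidene-7-oxo-6-(triethylsilyloxy)octanoate | COC(=O)C(=C)[C@@H](C(OC)OC)[C@H](O)C[C@@](C)(O[Si](CC)(CC)CC)C(C)=O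
F10 | step 11 | methyl (3R,4R,6R)-3-(dimethoxymethyl)-6-methyl-4-(3-methylbutanoyloxy)-2-methylidene-6-(triethylsilyloxy)-7-(trimethylsilyloxy)oct-7-enoate | COC(=O)C(=C)[C@@H](C(OC)OC)[C@H](OC(=O)CC(C)C)C[C@@](C)(O[Si](CC)(CC)CC)C(=C)O[Si](C)(C)C
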